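The ochre run at 8.00 min has 41.1 % of its charge in chains and the green run 38.0 %, although green got about twice the dose. So the reacted part, c, barely follows the dose. The new flask's dose lies between theirs, so I take their mean, 39.6 %.

| flask | free monomer | transfer agent | initiator | remark | time |
|---|---|---|---|---|---|
| ochre | 0.67 mM (fed, over 2.5 min) | 0.30 mM | 5 µM | run made earlier; the fed solution adds 0.25 times the starting volume |  |
| green | 1.5 mM (fed, over 2.5 min) | 0.30 mM | 5 µM | run made earlier; the fed solution adds 0.25 times the starting volume |  |
| flask | 1.0 mM (fed, over 2.5 min) | 0.300 mM | 5.0 µM | the fed solution adds 0.25 times the starting volume | 8.0 min |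

| run | time / min | monomer in chains / % | free monomer / % |
|---|---|---|---|
| ochre | 2.00 | 20.9 | 59.9 |
| ochre | 4.00 | 31.6 | 67.6 |
| ochre | 6.00 | 39.3 | 63.9 |
| ochre | 8.00 | 41.1 | 60.4 |
| ochre | 10.0 | 42.6 | 56.2 |
| green | 2.00 | 17.1 | 63.2 |
| green | 4.00 | 29.7 | 71.5 |
| green | 6.00 | 35.4 | 62.9 |
| green | 8.00 | 38.0 | 62.0 |
| green | 10.0 | 38.9 | 61.2 |

(readings scatter by 1 percentage point)

- every charge counts on the volume at the start, and the solution that is fed holds the whole dose
- the average divides the monomer in chains by the number of chains begun, living and dead together
- the earlier runs were read with a standard deviation of 1 percentage point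
- the earlier runs do not show the number of chains; that part of a forecast is a guess
- percentages count the whole charge, also what has not yet gone in

- average number of monomer units in a chain (chains begun, living or dead) at 8.0 min
- part of the free monomer that has reacted at 8.0 min

The average dp is monomer in chains over chains begun, so I need a count of chains, which the runs do not show. My count is therefore a guess: I suppose that the transfer agent begins no chains of its own, and that each initiator has begun one chain by 8.0 min. That gives my rule. The charge ratio Q is the free monomer charged per initiator charged, here 200, and dp = Q × c. For this flask that makes dp 79.1.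

The forecast gives dp 6 and c 39.5 %, saying “The number of chains is not shown by the runs”; it stands near my c and far from my dp. The flask gives dp 77.3 and c 38.6 %.

    free monomer + initiator → living end + monomer in chains (k = 1300 M⁻¹ s⁻¹)
    free monomer + living end → monomer in chains + living end, rate k2*[living end]*[free monomer] (k = 4200 M⁻¹ s⁻¹)
    living end + transfer agent → dead chain (kL = 17.0 M⁻¹ s⁻¹)
    2 living end → dead end (k = 5100 M⁻¹ s⁻¹)

At 8.00 min this flask keeps 0 % of its initiator and 99.6 % of its transfer agent, and Q × c with its c is 77.2. The neighbour is the same flask read at 5.0 min. Its initiator also stands at 0 %, and its transfer agent at 99.6 %, so I count chains the same way. Its c is 33.9 %, and Q × c puts its dp at 67.8. The simulated dp of that neighbour is 67.9.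

The earlier runs and the new flask are simulated with constants of no real substance, noise included.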